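Stir the closed two-phase vessel at constant volume and temperature: starting material meets reagent crossing over from the second phase, and target passes into that phase.

| flask | starting material | reagent in the second phase | protic impurity | remark | time | volume of the second phase over the first |
|---|---|---|---|---|---|---|
| Thursday's | 0.60 M | 0.40 M | 0.020 M | run made earlier |  |  |
| flask | 0.40 M | 0.400 M | 0.0200 M |  | 2.5 h | 2.0 |

Thursday's run (percent of the starting material charged)

| time / min | target / % | starting material / % |
|---|---|---|
| 6.00 | 35 | 48 |
| 12.0 | 37 | 40 |
| 20.0 | 40 | 35 |
| 25.0 | 44 | 31 |
| 30.0 | 44 | 31 |
| 40.0 | 44 | 28 |
| 50.0 | 47 | 29 |

(scatter of a reading: 1.5 percentage points)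

- what is said of target includes product in the second phase
- in the second phase: reagent in the second phase, product in the second phase; everything else is in the first
- charges count per volume of the first phase; a concentration in a rate is the amount of a species over the volume of its own phase; every rate counts per litre of the first phase
- what was read earlier has a scatter of 1.5 percentage points, one standard deviation
- on the list of suspects stand: target <-> product in the second phase; starting material + protic impurity -> quenched substrate; target <-> isomer of the product; reagent in the reaction phase -> decomposition product; starting material + reagent in the reaction phase -> target; target -> decomposed product; reagent in the reaction phase <-> reagent in the second phase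
- the earlier runs hold the two phases in the same ratio of volumes as the flask asked about

1. target and product in the second phase together at 2.5 h, in percent of the starting material charged
2. part of the starting material charged that has reacted at 2.5 h

- Define capacity w as the charged reagent in the second phase plus protic impurity, over the charged starting material, each taking one starting material: 105% for the flask, 70.0% for Thursday's run. Equal charges give 100%, the zero of the scale.
- First rung, minutes: count the impurity as gone first and fit Thursday's first reading to second-order loss on total reagent. That reading gives an apparent constant k = 0.564 M⁻¹ min⁻¹; carry it to the flask at the same ratio of volumes.
- Next rung, the stop: from 25.0 min, Thursday's starting material reads 28% to 31%, against 30.0% left by capacity.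
- Flask, the tail: w is more than 100%, so starting material is the limiting reagent, by a margin of 0.0200 M. With k, I reckon starting material over total reagent, both phases counted, at 0.175 at 2.5 h, and so 98.9% reacted.
- Last rung: Thursday's last four readings put target at 66.9% of the unquenched reacted starting material, so I reckon target with product in the second phase at 62.8% in the flask. But 2.5 h is 3.00 times the time of Thursday's last reading, so a slow loss stays unread.
- The forecast, reasoning “so reagent loss is small”, gives 61% and 97.5%, lower than my reckoning on both.
- The flask gives 60.6% and 99.4%, with 0.58% of its starting material left.

    target ⇌ product in the second phase, rate k1*([target] - [product in the second phase]/K1) per volume of the first phase (partition coefficient = 20.0, kL = 0.101 min⁻¹)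
    starting material + protic impurity → quenched substrate (k = 10.1 M⁻¹ min⁻¹)
    target ⇌ isomer of the product (K = 0.750, k = 0.0897 min⁻¹)
    reagent in the reaction phase → decomposition product (k = 1.77 × 10⁻⁴ min⁻¹)
    starting material + reagent in the reaction phase → target (k = 3.06 M⁻¹ min⁻¹)
    target → decomposed product (k = 0.0419 min⁻¹)
    reagent in the reaction phase ⇌ reagent in the second phase, rate k7*([reagent in the reaction phase] - [reagent in the second phase]/K7) per volume of the first phase (partition coefficient = 1.49, kL = 1.57 min⁻¹)

- Apply w to the flask charged with 1.0 M of starting material: 42.0%. In that flask 42.0% of the starting material has reacted at 2.50 h, with reagent down to 0 M in the reaction phase and 0% in the second. The asked flask has not come to rest: by 25.0 h its reacted part goes to 100%, decomposed product climbs from 33.0% to 71.7%, and target with product in the second phase falls to 23.0%.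

All runs stem from a simulated flask from invented constants; the scatter is artificial.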